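## Retrosynthetic overview

1. Target 28 ⇒ Stille coupling at the central single bond of the tetraene: dienyl iodide 14 (lactone half) + dienyl stannane 27 (dihydropyran half); the polyene is made last.
2. Enabling feature: number the oxolanone O1, C2 (CH carrying the propanoate), C3 (quaternary; Me and the tetraene), C4 (CHMe), C5 (C=O). The side-chain ester carbon and ring C4 are the two ends of a β-dicarbonyl opened by retro-Claisen, and C3 is the substituted end of an allyl unit (it carries the first E-alkene). Re-joining ester C to C4 gives the 2-oxabicyclo[2.2.1]heptane-3,5-dione 11, the ring system of the presumed polyketide parent.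
3. 11 ⇒ β-keto-δ-lactone 10 by a palladium-catalysed bridging allylic alkylation that forms C3–C4 (γ-lactone and a temporary cyclopentanone close together; the quaternary centre comes by chirality relay from an (S)-glyceraldehyde-derived carbonate). Methanol then cuts the cyclopentanone (retro-Claisen) to 12. 10 ⇒ anti-aldol of dipropionyl imide 8 with enal 5.
4. 27 ⇒ hetero-Diels–Alder dihydropyranone 19; hydroxylation at C3 anti to the side chain; axial methyl cuprate addition with enol triflate capture; triflate reduction.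
5. Ring order: δ-lactone (10) → γ-lactone + cyclopentanone (11) → cyclopentanone opened (12); dihydropyranone (19) → 3,6-dihydro-2H-pyran (24).

Key step: step 7

Assumption: the (R)-binaphthol aluminium catalyst of step 11 is taken to give the (2R)-dihydropyranone; if the sense proves opposite, the antipodal ligand is used and nothing else changes. The boron aldol of step 5 is taken to be 2,4-anti/4,5-anti, and is run with whichever auxiliary enantiomer delivers the drawn configuration.

## Route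

Step 1
Reactants: 1 (S)-2,2-dimethyl-1,3-dioxolane-4-carbaldehyde; 2 2-(triphenylphosphoranylidene)propanal
Product: 3 (E)-3-[(4R)-2,2-dimethyl-1,3-dioxolan-4-yl]-2-methylprop-2-enal
Conditions: toluene, 60 °C
Reagents that add atoms: none
Why: Wittig olefination with a stabilised ylide should give the (E)-trisubstituted enal and leaves the dioxolane stereocentre untouched.

Step 2
Reactants: 3 (E)-3-[(4R)-2,2-dimethyl-1,3-dioxolan-4-yl]-2-methylprop-2-enal
Product: 4 (2E,4R)-4,5-dihydroxy-2-methylpent-2-enal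
Conditions: AcOH/H2O (4:1), 40 °C
Reagents that add atoms: none
Why: Acid-catalysed acetal hydrolysis; the (E)-alkene keeps the hydroxyls away from the aldehyde, so the diol should stay open-chain.

Step 3
Reactants: 4 (2E,4R)-4,5-dihydroxy-2-methylpent-2-enal
Product: 5 (E)-2-methyl-3-[(4R)-2-oxo-1,3-dioxolan-4-yl]prop-2-enal
Conditions: 1,1'-carbonyldiimidazole, CH2Cl2, 0 °C → rt
Reagents that add atoms: 1,1'-carbonyldiimidazole, O=C(n1ccnc1)n1ccnc1
Why: Cyclic carbonate formation from a 1,2-diol by double acyl transfer installs the allylic leaving group for step 7 without touching the aldehyde.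

Step 4
Reactants: 6 4-benzyl-3-propanoyl-1,3-oxazolidin-2-one (the enantiomer that furnishes the drawn configurations of 8 and 9); 7 propanoyl chloride
Product: 8 4-benzyl-3-[(2S)-2-methyl-3-oxopentanoyl]-1,3-oxazolidin-2-one
Conditions: LiN(i-Pr)2, THF, −78 °C; then 7, −78 °C
Reagents that add atoms: none
Why: Claisen-type C-acylation of the chelated Z-lithium enolate occurs anti to the benzyl group, so the chosen enantiomer of 6 sets C2 (S), which stays configurationally stable because allylic strain blocks enolisation at that carbon.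

Step 5
Reactants: 8 4-benzyl-3-[(2S)-2-methyl-3-oxopentanoyl]-1,3-oxazolidin-2-one; 5 (E)-2-methyl-3-[(4R)-2-oxo-1,3-dioxolan-4-yl]prop-2-enal
Product: 9 4-benzyl-3-[(2S,4R,5S,6E)-5-hydroxy-2,4,6-trimethyl-3-oxo-7-[(4R)-2-oxo-1,3-dioxolan-4-yl]hept-6-enoyl]-1,3-oxazolidin-2-one
Conditions: (c-C6H11)2BCl, Me2NEt, Et2O, 0 °C; then 5, −78 → −20 °C; MeOH, pH 7 buffer, H2O2, 0 °C
Reagents that add atoms: none
Why: Boron-mediated anti-selective aldol reaction of a chiral β-keto imide: the E-dicyclohexylboron enolate adds through a chair transition state (4,5-anti) and the C2 methyl centre directs the enolate face (2,4-anti), which sets C4 (R) and C5 (S).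

Step 6
Reactants: 9 4-benzyl-3-[(2S,4R,5S,6E)-5-hydroxy-2,4,6-trimethyl-3-oxo-7-[(4R)-2-oxo-1,3-dioxolan-4-yl]hept-6-enoyl]-1,3-oxazolidin-2-one
Product: 10 (5R,6S)-4-hydroxy-3,5-dimethyl-6-[(E)-1-[(4R)-2-oxo-1,3-dioxolan-4-yl]prop-1-en-2-yl]-5,6-dihydro-2H-pyran-2-one (enol form of the β-keto-δ-lactone)
Conditions: DBU (1.2 equiv), CH2Cl2, 0 °C → rt; 1 M HCl wash
Reagents that add atoms: none
Why: Base-induced lactonisation (6-exo-trig acyl transfer of the C5 alkoxide onto the activated imide carbonyl) expels the auxiliary and gives the enolised β-keto lactone, in which the former C2 is no longer stereogenic.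

Step 7
Reactants: 10 (5R,6S)-4-hydroxy-3,5-dimethyl-6-[(E)-1-[(4R)-2-oxo-1,3-dioxolan-4-yl]prop-1-en-2-yl]-5,6-dihydro-2H-pyran-2-one
Product: 12 methyl (2R)-2-[(2S,3R,4R)-3-[(E)-3-hydroxyprop-1-enyl]-3,4-dimethyl-5-oxooxolan-2-yl]propanoate, via bicyclic keto-lactone 11 (not isolated)
Conditions: Pd2(dba)3·CHCl3 (2.5 mol %), dppe (6 mol %), THF (0.005 M), 40 °C; then MeOH (20 equiv), NaOMe (0.2 equiv), −40 → 0 °C; AcOH
Reagents that add atoms: methanol, CO
Why: Proposed new method: zerovalent palladium ionises the vinyl cyclic carbonate anti to its C–O bond (CO2 is lost and the alkoxide takes the enol proton), the enolate carbon C3 of the β-keto-δ-lactone attacks the methyl-bearing allyl terminus anti to the metal to forge the oxolanone C3–C4 bond of strained dione 11, and methoxide then adds to the ketone of 11 so that retro-Claisen cleavage relieves the strain, unveils the methyl ester and leaves a lactone enolate that is protonated; this copies the presumed biosynthesis (C-alkylation of the β-keto acyl terminus at the allylic carbon, then methanolysis). The closest known reaction types are the neutral Tsuji–Trost vinylcyclopentane annulation of β-dicarbonyl compounds with vinyl epoxides or vinyl cyclic carbonates and the retro-Dieckmann opening of non-enolisable β-keto esters, but a bridging closure across a six-membered β-keto lactone onto a fully substituted allyl terminus has not been shown. Both rings of 11 (γ-lactone and cyclopentanone) close in the 5-exo mode with the allyl unit exocyclic. The quaternary centre (oxolanone C3) is set by 1,3-chirality transfer (anti ionisation, anti attack) from the (4R)-carbonate carbon through the syn-substituted allyl complex, matched with the rotamer that holds the bulky allyl–metal unit over the unsubstituted ring-oxygen bridge, while the bridgehead centre of 11 is fixed by the tether and erased on ring opening. The α-methine (oxolanone C4) is set by kinetic protonation of the lactone enolate from the face opposite the C2 side chain. The step needs C- over O-alkylation and proximal over distal attack, both secured by geometry (the O-alkylated product would be an anti-Bredt enol ether, distal attack an E-cycloheptene), and ketone over lactone cleavage by methoxide, which is tolerable because lactone opening only returns a hydroxy β-keto ester that re-closes to 11.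

Step 8
Reactants: 12 methyl (2R)-2-[(2S,3R,4R)-3-[(E)-3-hydroxyprop-1-enyl]-3,4-dimethyl-5-oxooxolan-2-yl]propanoate
Product: 13 methyl (2R)-2-[(2S,3R,4R)-3,4-dimethyl-5-oxo-3-[(E)-3-oxoprop-1-enyl]oxolan-2-yl]propanoate
Conditions: MnO2, CH2Cl2, rt
Reagents that add atoms: none
Why: Allylic alcohol oxidation on MnO2 is neutral, so the enal should form without epimerising the lactone α-carbon.

Step 9
Reactants: 13 methyl (2R)-2-[(2S,3R,4R)-3,4-dimethyl-5-oxo-3-[(E)-3-oxoprop-1-enyl]oxolan-2-yl]propanoate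
Product: 14 methyl (2R)-2-[(2S,3R,4R)-3-[(1E,3E)-4-iodobuta-1,3-dienyl]-3,4-dimethyl-5-oxooxolan-2-yl]propanoate
Conditions: CHI3, CrCl2, THF, 0 °C → rt, dark
Reagents that add atoms: iodoform, IC(I)I
Why: Takai olefination: the gem-dichromium carbenoid made from CHI3 and CrCl2 adds to the aldehyde and eliminates to the (E)-alkenyl iodide, and esters and lactones are inert to it.

Step 10
Reactants: 15 (tert-butyldimethylsilyloxy)acetaldehyde; 2 2-(triphenylphosphoranylidene)propanal
Product: 16 (E)-4-(tert-butyldimethylsilyloxy)-2-methylbut-2-enal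
Conditions: toluene, 80 °C
Reagents that add atoms: none
Why: Wittig olefination with the stabilised ylide should give the (E)-enal.

Step 11
Reactants: 16 (E)-4-(tert-butyldimethylsilyloxy)-2-methylbut-2-enal; 17 (1E,3Z)-1-methoxy-2-methyl-3-(trimethylsilyloxy)penta-1,3-diene
Product: 19 (2R)-2-[(E)-4-(tert-butyldimethylsilyloxy)but-2-en-2-yl]-3,5-dimethyl-2,3-dihydro-4H-pyran-4-one (both C3 epimers), via Diels-Alder cycloadduct 18 (not isolated)
Conditions: (R)-3,3'-bis(triphenylsilyl)-1,1'-bi-2-naphthol (10 mol %), AlMe3 (10 mol %), toluene, −20 °C; then CF3CO2H (cat.), CH2Cl2, 0 °C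
Reagents that add atoms: none
Why: Lewis acid-catalysed hetero-Diels–Alder reaction of a 1-methoxy-3-silyloxy diene, in which the chiral aluminium binaphtholate selects the aldehyde face and sets C2 (R), while acid then eliminates methanol to the enone; the C3 centre need not be controlled because step 12 planarises it.

Step 12
Reactants: 19 (2R)-2-[(E)-4-(tert-butyldimethylsilyloxy)but-2-en-2-yl]-3,5-dimethyl-2,3-dihydro-4H-pyran-4-one
Product: 20 (2S,3S)-2-[(E)-4-(tert-butyldimethylsilyloxy)but-2-en-2-yl]-3-hydroxy-3,5-dimethyl-2,3-dihydro-4H-pyran-4-one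
Conditions: KN(SiMe3)2, THF, −78 °C; 2-(phenylsulfonyl)-3-phenyloxaziridine, −78 °C; NH4Cl
Reagents that add atoms: 2-(phenylsulfonyl)-3-phenyloxaziridine, O=S(=O)(N1OC1c1ccccc1)c1ccccc1
Why: Enolate hydroxylation with an N-sulfonyloxaziridine: both C3 epimers give one cross-conjugated dienolate, and oxygen should enter anti to the adjacent C2 side chain, which places OH trans to it and sets C3 (S).

Step 13
Reactants: 20 (2S,3S)-2-[(E)-4-(tert-butyldimethylsilyloxy)but-2-en-2-yl]-3-hydroxy-3,5-dimethyl-2,3-dihydro-4H-pyran-4-one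
Product: 21 (2S,3S)-2-[(E)-4-(tert-butyldimethylsilyloxy)but-2-en-2-yl]-3,5-dimethyl-3-(triethylsilyloxy)-2,3-dihydro-4H-pyran-4-one
Conditions: Et3SiOTf, 2,6-lutidine, CH2Cl2, −78 → 0 °C
Reagents that add atoms: triethylsilyl trifluoromethanesulfonate, CC[Si](CC)(CC)OS(=O)(=O)C(F)(F)F
Why: Silylation of the tertiary alcohol with a silyl triflate keeps a free alkoxide out of the cuprate and triflation chemistry of step 14.

Step 14
Reactants: 21 (2S,3S)-2-[(E)-4-(tert-butyldimethylsilyloxy)but-2-en-2-yl]-3,5-dimethyl-3-(triethylsilyloxy)-2,3-dihydro-4H-pyran-4-one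
Product: 23 (2S,3S,6S)-2-[(E)-4-(tert-butyldimethylsilyloxy)but-2-en-2-yl]-3,5,6-trimethyl-3-(triethylsilyloxy)-3,6-dihydro-2H-pyran-4-yl trifluoromethanesulfonate, via lithium enolate 22 (not isolated)
Conditions: Me2CuLi (from MeLi and CuI), Et2O, −78 → −30 °C; then N-(5-chloropyridin-2-yl)triflimide, THF, −78 → 0 °C
Reagents that add atoms: lithium dimethylcuprate, [Li+].C[Cu-]C; N-(5-chloropyridin-2-yl)bis(trifluoromethanesulfonyl)imide, O=S(=O)(N(c1ccc(Cl)cn1)S(=O)(=O)C(F)(F)F)C(F)(F)F
Why: Cuprate conjugate addition to the vinylogous ester proceeds by axial attack anti to the C2 substituent (2,6-trans, C6 (S)), and the enolate, which can only lie toward C5 because C3 has no hydrogen, is captured as the enol triflate.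

Step 15
Reactants: 23 (2S,3S,6S)-2-[(E)-4-(tert-butyldimethylsilyloxy)but-2-en-2-yl]-3,5,6-trimethyl-3-(triethylsilyloxy)-3,6-dihydro-2H-pyran-4-yl trifluoromethanesulfonate
Product: 24 tert-butyldimethyl{[(E)-3-[(2S,3R,6S)-3,5,6-trimethyl-3-(triethylsilyloxy)-3,6-dihydro-2H-pyran-2-yl]but-2-enyl]oxy}silane
Conditions: Pd(OAc)2 (5 mol %), PPh3, Bu3N, HCO2H, DMF, 60 °C
Reagents that add atoms: none
Why: Palladium-catalysed formate reduction of an enol triflate (oxidative addition to zerovalent palladium, formate exchange, decarboxylation, reductive elimination) gives the trisubstituted ring alkene without touching a stereocentre.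

Step 16
Reactants: 24 tert-butyldimethyl{[(E)-3-[(2S,3R,6S)-3,5,6-trimethyl-3-(triethylsilyloxy)-3,6-dihydro-2H-pyran-2-yl]but-2-enyl]oxy}silane
Product: 25 (2S,3R,6S)-2-[(E)-4-hydroxybut-2-en-2-yl]-3,5,6-trimethyl-3,6-dihydro-2H-pyran-3-ol
Conditions: Bu4NF, THF, 0 °C → rt; NH4Cl
Reagents that add atoms: none
Why: Fluoride desilylation removes both silyl ethers under non-acidic conditions that spare the tertiary allylic alcohol.

Step 17
Reactants: 25 (2S,3R,6S)-2-[(E)-4-hydroxybut-2-en-2-yl]-3,5,6-trimethyl-3,6-dihydro-2H-pyran-3-ol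
Product: 26 (E)-3-[(2S,3R,6S)-3-hydroxy-3,5,6-trimethyl-3,6-dihydro-2H-pyran-2-yl]but-2-enal
Conditions: MnO2, CH2Cl2, rt
Reagents that add atoms: none
Why: MnO2 oxidation takes only the primary allylic alcohol, since the tertiary one has no carbinol hydrogen.

Step 18
Reactants: 26 (E)-3-[(2S,3R,6S)-3-hydroxy-3,5,6-trimethyl-3,6-dihydro-2H-pyran-2-yl]but-2-enal
Product: 27 (2S,3R,6S)-3,5,6-trimethyl-2-[(2E,4E)-5-(tributylstannyl)penta-2,4-dien-2-yl]-3,6-dihydro-2H-pyran-3-ol
Conditions: Bu3SnCHI2, CrCl2, DMF/THF, rt, dark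
Reagents that add atoms: (diiodomethyl)tributylstannane, CCCC[Sn](CCCC)(CCCC)C(I)I
Why: Takai-type chromium-mediated stannyl-olefination converts the enal into the (E)-alkenylstannane and tolerates the free tertiary hydroxyl.

Step 19
Reactants: 14 methyl (2R)-2-[(2S,3R,4R)-3-[(1E,3E)-4-iodobuta-1,3-dienyl]-3,4-dimethyl-5-oxooxolan-2-yl]propanoate; 27 (2S,3R,6S)-3,5,6-trimethyl-2-[(2E,4E)-5-(tributylstannyl)penta-2,4-dien-2-yl]-3,6-dihydro-2H-pyran-3-ol
Product: 28 methyl (2R)-2-[(2S,3R,4R)-3-[(1E,3E,5E,7E)-8-[(2S,3R,6S)-3-hydroxy-3,5,6-trimethyl-3,6-dihydro-2H-pyran-2-yl]nona-1,3,5,7-tetraenyl]-3,4-dimethyl-5-oxooxolan-2-yl]propanoate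
Conditions: Pd2(dba)3 (5 mol %), AsPh3 (20 mol %), DMF, rt, degassed, dark
Reagents that add atoms: none
Why: Stille cross-coupling (oxidative addition of the dienyl iodide, tin-to-palladium transfer, reductive elimination) joins the two sp2 carbons with retention of all alkene geometries under neutral conditions that spare the lactone α-carbon and the tertiary allylic alcohol.

## Compound list

1 | (S)-2,2-dimethyl-1,3-dioxolane-4-carbaldehyde | O=C[C@@H]1COC(C)(C)O1 | starting material
2 | 2-(triphenylphosphoranylidene)propanal | CC(C=O)=P(c1ccccc1)(c1ccccc1)c1ccccc1 | starting material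
3 | (E)-3-[(4R)-2,2-dimethyl-1,3-dioxolan-4-yl]-2-methylprop-2-enal | O=C/C(C)=C/[C@@H]1COC(C)(C)O1 | intermediate
4 | (2E,4R)-4,5-dihydroxy-2-methylpent-2-enal | O=C/C(C)=C/[C@@H](O)CO | intermediate
5 | (E)-2-methyl-3-[(4R)-2-oxo-1,3-dioxolan-4-yl]prop-2-enal | O=C/C(C)=C/[C@@H]1COC(=O)O1 | intermediate
6 | 4-benzyl-3-propanoyl-1,3-oxazolidin-2-one (one enantiomer; the SMILES of 6, 8, 9, F1 and F2 omit the configuration of the auxiliary) | CCC(=O)N1C(Cc2ccccc2)COC1=O | starting material
7 | propanoyl chloride | CCC(Cl)=O | starting material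
8 | 4-benzyl-3-[(2S)-2-methyl-3-oxopentanoyl]-1,3-oxazolidin-2-one | CCC(=O)[C@H](C)C(=O)N1C(Cc2ccccc2)COC1=O | intermediate
9 | 4-benzyl-3-[(2S,4R,5S,6E)-5-hydroxy-2,4,6-trimethyl-3-oxo-7-[(4R)-2-oxo-1,3-dioxolan-4-yl]hept-6-enoyl]-1,3-oxazolidin-2-one | O=C(N1C(Cc2ccccc2)COC1=O)[C@@H](C)C(=O)[C@H](C)[C@H](O)/C(C)=C/[C@@H]1COC(=O)O1 | intermediate
10 | (5R,6S)-4-hydroxy-3,5-dimethyl-6-[(E)-1-[(4R)-2-oxo-1,3-dioxolan-4-yl]prop-1-en-2-yl]-5,6-dihydro-2H-pyran-2-one | CC1=C(O)[C@H](C)[C@@H](/C(C)=C/[C@@H]2COC(=O)O2)OC1=O | intermediate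
11 | (1S,4S,6R,7R)-7-[(E)-3-hydroxyprop-1-enyl]-4,6,7-trimethyl-2-oxabicyclo[2.2.1]heptane-3,5-dione | O=C1[C@H](C)[C@@H]2OC(=O)[C@@]1(C)[C@@]2(C)/C=C/CO | intermediate (not isolated)
12 | methyl (2R)-2-[(2S,3R,4R)-3-[(E)-3-hydroxyprop-1-enyl]-3,4-dimethyl-5-oxooxolan-2-yl]propanoate | COC(=O)[C@H](C)[C@@H]1OC(=O)[C@H](C)[C@@]1(C)/C=C/CO | intermediate
13 | methyl (2R)-2-[(2S,3R,4R)-3,4-dimethyl-5-oxo-3-[(E)-3-oxoprop-1-enyl]oxolan-2-yl]propanoate | COC(=O)[C@H](C)[C@@H]1OC(=O)[C@H](C)[C@@]1(C)/C=C/C=O | intermediate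
14 | methyl (2R)-2-[(2S,3R,4R)-3-[(1E,3E)-4-iodobuta-1,3-dienyl]-3,4-dimethyl-5-oxooxolan-2-yl]propanoate | COC(=O)[C@H](C)[C@@H]1OC(=O)[C@H](C)[C@@]1(C)/C=C/C=C/I | intermediate
15 | (tert-butyldimethylsilyloxy)acetaldehyde | CC(C)(C)[Si](C)(C)OCC=O | starting material
16 | (E)-4-(tert-butyldimethylsilyloxy)-2-methylbut-2-enal | O=C/C(C)=C/CO[Si](C)(C)C(C)(C)C | intermediate
17 | (1E,3Z)-1-methoxy-2-methyl-3-(trimethylsilyloxy)penta-1,3-diene | CO/C=C(C)/C(=C/C)O[Si](C)(C)C | starting material
18 | (2R)-2-[(E)-4-(tert-butyldimethylsilyloxy)but-2-en-2-yl]-6-methoxy-3,5-dimethyl-4-(trimethylsilyloxy)-3,6-dihydro-2H-pyran (C3 and C6 epimers) | COC1O[C@@H](/C(C)=C/CO[Si](C)(C)C(C)(C)C)C(C)C(O[Si](C)(C)C)=C1C | intermediate (not isolated)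
19 | (2R)-2-[(E)-4-(tert-butyldimethylsilyloxy)but-2-en-2-yl]-3,5-dimethyl-2,3-dihydro-4H-pyran-4-one (C3 epimers) | CC1=CO[C@@H](/C(C)=C/CO[Si](C)(C)C(C)(C)C)C(C)C1=O | intermediate
20 | (2S,3S)-2-[(E)-4-(tert-butyldimethylsilyloxy)but-2-en-2-yl]-3-hydroxy-3,5-dimethyl-2,3-dihydro-4H-pyran-4-one | CC1=CO[C@@H](/C(C)=C/CO[Si](C)(C)C(C)(C)C)[C@](C)(O)C1=O | intermediate
21 | (2S,3S)-2-[(E)-4-(tert-butyldimethylsilyloxy)but-2-en-2-yl]-3,5-dimethyl-3-(triethylsilyloxy)-2,3-dihydro-4H-pyran-4-one | CC1=CO[C@@H](/C(C)=C/CO[Si](C)(C)C(C)(C)C)[C@](C)(O[Si](CC)(CC)CC)C1=O | intermediate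
22 | lithium (2S,3S,6S)-2-[(E)-4-(tert-butyldimethylsilyloxy)but-2-en-2-yl]-3,5,6-trimethyl-3-(triethylsilyloxy)-3,6-dihydro-2H-pyran-4-olate | C[C@@H]1O[C@@H](/C(C)=C/CO[Si](C)(C)C(C)(C)C)[C@](C)(O[Si](CC)(CC)CC)C(O[Li])=C1C | intermediate (not isolated)
23 | (2S,3S,6S)-2-[(E)-4-(tert-butyldimethylsilyloxy)but-2-en-2-yl]-3,5,6-trimethyl-3-(triethylsilyloxy)-3,6-dihydro-2H-pyran-4-yl trifluoromethanesulfonate | C[C@@H]1O[C@@H](/C(C)=C/CO[Si](C)(C)C(C)(C)C)[C@](C)(O[Si](CC)(CC)CC)C(OS(=O)(=O)C(F)(F)F)=C1C | intermediate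
24 | tert-butyldimethyl{[(E)-3-[(2S,3R,6S)-3,5,6-trimethyl-3-(triethylsilyloxy)-3,6-dihydro-2H-pyran-2-yl]but-2-enyl]oxy}silane | C[C@@H]1O[C@@H](/C(C)=C/CO[Si](C)(C)C(C)(C)C)[C@](C)(O[Si](CC)(CC)CC)C=C1C | intermediate
25 | (2S,3R,6S)-2-[(E)-4-hydroxybut-2-en-2-yl]-3,5,6-trimethyl-3,6-dihydro-2H-pyran-3-ol | C[C@@H]1O[C@@H](/C(C)=C/CO)[C@](C)(O)C=C1C | intermediate
26 | (E)-3-[(2S,3R,6S)-3-hydroxy-3,5,6-trimethyl-3,6-dihydro-2H-pyran-2-yl]but-2-enal | C[C@@H]1O[C@@H](/C(C)=C/C=O)[C@](C)(O)C=C1C | intermediate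
27 | (2S,3R,6S)-3,5,6-trimethyl-2-[(2E,4E)-5-(tributylstannyl)penta-2,4-dien-2-yl]-3,6-dihydro-2H-pyran-3-ol | C[C@@H]1O[C@@H](/C(C)=C/C=C/[Sn](CCCC)(CCCC)CCCC)[C@](C)(O)C=C1C | intermediate
28 | methyl (2R)-2-[(2S,3R,4R)-3-[(1E,3E,5E,7E)-8-[(2S,3R,6S)-3-hydroxy-3,5,6-trimethyl-3,6-dihydro-2H-pyran-2-yl]nona-1,3,5,7-tetraenyl]-3,4-dimethyl-5-oxooxolan-2-yl]propanoate | COC(=O)[C@H](C)[C@@H]1OC(=O)[C@H](C)[C@@]1(C)/C=C/C=C/C=C/C=C(\C)[C@@H]1O[C@@H](C)C(C)=C[C@@]1(C)O | target

## Step count and risks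

Total step count: 19. Longest linear sequence: 10 steps (15 → 28, steps 10–19).

The three steps most likely to fail:

1. Step 7 (Proposed new method). What may go wrong: the strained bridging C–C closure may be slower than β-hydride elimination or intermolecular alkylation of the allyl–palladium intermediate, or may be undone by re-ionisation before methanolysis. The fallback uses known chemistry, sets out from 9 and comes back at 11; it closes the rings in the other, biosynthetic order. Silylation of 9 (t-BuMe2SiOTf, 2,6-lutidine, CH2Cl2) gives the silyl ether of the aldol adduct F1. Pd2(dba)3·CHCl3/dppe in THF then closes only the unstrained carbocycle by a Tsuji–Trost cyclopentanone annulation (C2 of the β-dicarbonyl attacks the proximal allyl terminus, 5-exo, CO2 lost, same chirality transfer), which gives the 2-acyl-3-alkenylcyclopentanone F2. HF·pyridine removes the silyl group, and in the epimer whose imide is cis to the oxygen the freed hydroxyl acylates itself with loss of the oxazolidinone to give 11. Compound 11 is then opened with NaOMe/MeOH as in the second half of step 7.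

2. Step 14. What may go wrong: sluggish conjugate addition to an α-methylated vinylogous ester flanked by a quaternary centre, or incomplete capture of the enolate by the triflating agent. The fallback sets out from 21 and comes back at 24. Luche 1,2-reduction (NaBH4, CeCl3·7H2O, MeOH, −78 °C) gives the allylic alcohol F3 (either C4 epimer serves), and acetylation (Ac2O, pyridine) gives the allylic acetate F4. A Ferrier-type C-glycosylation with AlMe3 (CH2Cl2, −78 → 0 °C) ionises the acetate to the allyl-oxocarbenium ion and delivers methyl to C6 trans to the C2 side chain, with transposition of the alkene to C4=C5, which gives 24 directly.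

3. Step 19. What may go wrong: slow tin-to-palladium transfer, which leaves time for homocoupling, protodestannylation or E/Z isomerisation of the dienyl partners. The fallback sets out from 26 and comes back at 28. Chromium-mediated boryl-olefination of 26 (Cl2CHB(pin), CrCl2, LiI, THF) gives the (E,E)-dienyl pinacol boronate F5, which is joined to 14 by Suzuki–Miyaura coupling (Pd(PPh3)4, TlOEt, THF/H2O, rt).

Further compounds

F1 | step 7 | 4-benzyl-3-[(2S,4R,5S,6E)-5-(tert-butyldimethylsilyloxy)-2,4,6-trimethyl-3-oxo-7-[(4R)-2-oxo-1,3-dioxolan-4-yl]hept-6-enoyl]-1,3-oxazolidin-2-one | O=C(N1C(Cc2ccccc2)COC1=O)[C@@H](C)C(=O)[C@H](C)[C@H](O[Si](C)(C)C(C)(C)C)/C(C)=C/[C@@H]1COC(=O)O1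
F2 | step 7 | 4-benzyl-3-{[3-(tert-butyldimethylsilyloxy)-2-[(E)-3-hydroxyprop-1-enyl]-1,2,4-trimethyl-5-oxocyclopentyl]carbonyl}-1,3-oxazolidin-2-one (ring configuration as in 11, acyl group cis to the silyloxy group) | O=C1[C@H](C)[C@H](O[Si](C)(C)C(C)(C)C)[C@](C)(/C=C/CO)[C@]1(C)C(=O)N1C(Cc2ccccc2)COC1=O
F3 | step 14 | 2-[(E)-4-(tert-butyldimethylsilyloxy)but-2-en-2-yl]-3,5-dimethyl-3-(triethylsilyloxy)-3,4-dihydro-2H-pyran-4-ol (C2 and C3 as in 21, C4 epimers) | CC1=CO[C@@H](/C(C)=C/CO[Si](C)(C)C(C)(C)C)[C@](C)(O[Si](CC)(CC)CC)C1O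
F4 | step 14 | 2-[(E)-4-(tert-butyldimethylsilyloxy)but-2-en-2-yl]-3,5-dimethyl-3-(triethylsilyloxy)-3,4-dihydro-2H-pyran-4-yl acetate (C2 and C3 as in 21, C4 epimers) | CC1=CO[C@@H](/C(C)=C/CO[Si](C)(C)C(C)(C)C)[C@](C)(O[Si](CC)(CC)CC)C1OC(C)=O
F5 | step 19 | (2S,3R,6S)-3,5,6-trimethyl-2-[(2E,4E)-5-(4,4,5,5-tetramethyl-1,3,2-dioxaborolan-2-yl)penta-2,4-dien-2-yl]-3,6-dihydro-2H-pyran-3-ol | C[C@@H]1O[C@@H](/C(C)=C/C=C/B2OC(C)(C)C(C)(C)O2)[C@](C)(O)C=C1C
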